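Dissolved gas could not rise above saturation in this flask, so I treated saturation as its ceiling. This is the bench as I handed it over.

the same everywhere: starting material 0.29 M; gas phase 16 mM (held)
- south: catalyst 3.6 mM; run made earlier
- south-east: catalyst 14 mM; run made earlier
- flask: catalyst 7.2 mM; time 2.0 d

| run | time / h | product / % | starting material / % |
|---|---|---|---|
| south | 3.00 | 6 | 98 |
| south | 8.00 | 11 | 87 |
| south | 15.0 | 26 | 77 |
| south | 40.0 | 47 | 52 |
| south-east | 3.00 | 21 | 78 |
| south-east | 8.00 | 39 | 60 |
| south-east | 15.0 | 65 | 37 |
| south-east | 40.0 | 93 | 8 |

(scatter of a reading: 2 percentage points)

- at the start none of the gas phase is in solution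

- amount of product at 2.0 d, in percent of the starting material charged
- concentration of dissolved gas in solution at 2.0 d, in percent of saturation

I reckoned with one quantity, the dose: catalyst concentration times time. The south run took 144 mM·h by 40.0 h and left 52% starting material. The south-east run left 60% at 112 mM·h and 37% at 210 mM·h, so the south reading lay between those two readings, as one curve of dose against starting material left asks at this charge of starting material and gas.

From the south-east reading at 15.0 h I took the dose constant, the natural logarithm of charged over left, per unit of dose: 0.00473 mM⁻¹ h⁻¹, a reading with its scatter. With the gas held, this is a pseudo-first-order picture.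

The flask takes 346 mM·h by 2.0 d, so I expected 19.5% starting material left and 80.5% product. I saw no lag in either run, so I put dissolved gas near its ceiling, without a figure of my own. I asked that the catalyst and the timing stay untouched, since the dose rests on them.

The forecast gave 80% product and 99% of saturation, reasoning that “gas transfer is not limiting and dissolved gas stays close to saturation”.

The flask gave 81.0% product, with dissolved gas at 98.8% of saturation.

    dissolved gas → decomposed reagent (k = 0.00340 min⁻¹)
    gas phase ⇌ dissolved gas, rate k2*(csat - [dissolved gas]) (kL = 0.450 min⁻¹)
    starting material + dissolved gas + catalyst → catalyst + product (k = 5.10 M⁻² min⁻¹)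

By 2.0 d the flask held 0.154 M of decomposed reagent beside 0.0158 M of dissolved gas, and that decomposition made no difference to the product. I then put the dose constant to the same flask with 0.0018 M of catalyst: its dose of 86.4 mM·h gave 66.5% starting material left, and that flask held 65.9%.

Readings and results were computed for an exercise.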